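Ring A is taken apart into three pieces: a methoxycarbene chromium complex that already carries rings C and B, bis(pinacolatoboryl)ethyne and one CO ligand. Their benzannulation forms C7–C8, C5–C6 and C4a–C5 in one operation and exploits the para relation on ring A between the C5 hydroxyl, peri to the C4 carbonyl of ring C, and the C8 methoxyl: the carbene carbon becomes C8, the CO becomes C5 and boron marks the C6 and C7 oxygens. The carbene complex is made regiospecifically from a comenic acid-derived pyranone-2-carbonyl chloride and K2Cr(CO)5, so that no pyranone has to be lithiated. Oxidation of both C–B bonds and methylation of the two new hydroxyls complete the route.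

Key step: step 6

Remark on the chemistry: the target has no stereocentre, so no step has to set one. The arene–Cr(CO)3 complex formed in the key step is written in SMILES with the metal fragment as a separate unit, because the η6 bond cannot be drawn. Comenic acid and (3-methoxyphenyl)boronic acid are taken as commercially available.

Step 1
Reactants: 1 comenic acid (5-hydroxy-4-oxo-4H-pyran-2-carboxylic acid)
Product: 2 6-bromo-5-hydroxy-4-oxo-4H-pyran-2-carboxylic acid
Conditions: Br2 (1.05 equiv), H2O, 0 °C → rt
Reagents that add atoms: bromine, BrBr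
Why: Electrophilic bromination of the enol should fall on C6 only, since C6 is the β-carbon of the C5 enol and is also activated by the ring oxygen, whereas C3 is deactivated by the neighbouring carboxyl group.

Step 2
Reactants: 2 6-bromo-5-hydroxy-4-oxo-4H-pyran-2-carboxylic acid
Product: 3 methyl 6-bromo-5-methoxy-4-oxo-4H-pyran-2-carboxylate
Conditions: MeI (3 equiv), K2CO3, DMF, rt
Reagents that add atoms: iodomethane, CI
Why: Williamson-type O-alkylation (SN2 on MeI) of the carboxylate and of the acidic enolic hydroxyl under K2CO3 should cap both oxygens as methyl groups and leave the vinylic bromide in place.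

Step 3
Reactants: 3 methyl 6-bromo-5-methoxy-4-oxo-4H-pyran-2-carboxylate; 4 (3-methoxyphenyl)boronic acid
Product: 6 5-methoxy-6-(3-methoxyphenyl)-4-oxo-4H-pyran-2-carboxylic acid, via methyl ester 5 (not isolated)
Conditions: Pd(PPh3)4 (5 mol %), K3PO4, 1,4-dioxane/H2O, 70 °C; then LiOH, rt; then 1 M HCl
Reagents that add atoms: lithium hydroxide, [Li+].[OH-]
Why: Suzuki–Miyaura coupling at the C6–Br bond, which is activated for oxidative addition to zerovalent palladium as the β-position of the pyranone enone, followed in the same pot by saponification of the activated methyl ester.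

Step 4
Reactants: 6 5-methoxy-6-(3-methoxyphenyl)-4-oxo-4H-pyran-2-carboxylic acid
Product: 7 5-methoxy-6-(3-methoxyphenyl)-4-oxo-4H-pyran-2-carbonyl chloride
Conditions: (COCl)2 (1.3 equiv), DMF (cat.), CH2Cl2, 0 °C → rt; evaporate, used crude
Reagents that add atoms: oxalyl chloride, O=C(Cl)C(Cl)=O
Why: Standard acid chloride formation through the Vilsmeier-type intermediate from oxalyl chloride and catalytic DMF, which should leave the methyl ethers and the acid-stable pyranone untouched.

Step 5
Reactants: 7 5-methoxy-6-(3-methoxyphenyl)-4-oxo-4H-pyran-2-carbonyl chloride; 8 chromium hexacarbonyl, Cr(CO)6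
Product: 11 pentacarbonyl{methoxy[5-methoxy-6-(3-methoxyphenyl)-4-oxo-4H-pyran-2-yl]methylidene}chromium, via dipotassium pentacarbonylchromate 9 (not isolated), via potassium acylchromate 10 (not isolated)
Conditions: Cr(CO)6, C8K (2.1 equiv), THF, −78 → 0 °C; then 7, THF, −78 → 0 °C; solvent switch; Me3OBF4 (1.1 equiv), CH2Cl2, −20 → 0 °C; all under Ar
Reagents that add atoms: trimethyloxonium tetrafluoroborate, C[O+](C)C.F[B-](F)(F)F
Why: Semmelhack–Hegedus carbene synthesis, in which the strongly nucleophilic K2Cr(CO)5 is acylated by the acid chloride and the anionic acylate oxygen is methylated by Me3OBF4 far faster than the neutral pyranone carbonyl, so the carbene carbon sits exactly where the carboxyl carbon of 7 was.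

Step 6
Reactants: 11 pentacarbonyl{methoxy[5-methoxy-6-(3-methoxyphenyl)-4-oxo-4H-pyran-2-yl]methylidene}chromium; 12 1,2-bis(4,4,5,5-tetramethyl-1,3,2-dioxaborolan-2-yl)ethyne
Product: 14 5-hydroxy-3,8-dimethoxy-2-(3-methoxyphenyl)-6,7-bis(4,4,5,5-tetramethyl-1,3,2-dioxaborolan-2-yl)chromen-4-one, via tricarbonylchromium arene complex 13 (not isolated)
Conditions: 12 (1.5 equiv), THF (0.05 M), 50 °C, Ar; then MeCN, 60 °C
Reagents that add atoms: none
Why: Proposed new method: thermal loss of one CO from 11 should let the alkyne bind and insert into the Cr=C bond, and CO insertion then gives a chromium-bound vinylketene whose third π unit is the pyranone C2=C3 bond. Ring A closes by thermal 6π electrocyclization of this dienylketene onto the pyranone CH carbon (the future C4a), and enolization of the cyclohexadienone gives the C5 phenol, held on chromium as complex 13 until acetonitrile displaces the metal. The closest known reaction type is the Dötz benzannulation of alkenyl- and heteroaryl(methoxy)carbene chromium complexes with alkynylboronates; neither a 4-pyranon-2-yl carbene nor the doubly borylated alkyne has been shown in it. No stereocentre is formed. The para relation of the C8 methoxyl and the C5 hydroxyl follows from the mechanism, because the carbene carbon and the inserted CO end up across the new ring, and the symmetrical alkyne leaves no regiochemical choice. Benzannulation has to outrun cyclobutenone, furan and CO-free annulation products as well as protodeboronation, which should be favoured by THF as coordinating solvent, moderate temperature, high dilution and the alkene-like character of the pyranone C2=C3 bond.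

Step 7
Reactants: 14 5-hydroxy-3,8-dimethoxy-2-(3-methoxyphenyl)-6,7-bis(4,4,5,5-tetramethyl-1,3,2-dioxaborolan-2-yl)chromen-4-one
Product: 15 5,6,7-trihydroxy-3,8-dimethoxy-2-(3-methoxyphenyl)chromen-4-one
Conditions: NaBO3·4H2O (6 equiv), THF/H2O (1:1), 0 °C → rt, Ar; NH4Cl work-up
Reagents that add atoms: sodium perborate, [Na+].[O-]OB=O
Why: Oxidation of arylboronic esters by NaBO3 (1,2-shift of the aryl carbon from boron to oxygen) should replace each boron by a hydroxyl at the same carbon under conditions mild enough for the pyranone double bond and the methyl ethers.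

Step 8
Reactants: 15 5,6,7-trihydroxy-3,8-dimethoxy-2-(3-methoxyphenyl)chromen-4-one
Product: 16 emmaosunin, 5-hydroxy-3,6,7,8-tetramethoxy-2-(3-methoxyphenyl)chromen-4-one
Conditions: MeI (2.2 equiv), K2CO3 (2.5 equiv), acetone, 40 °C, Ar
Reagents that add atoms: iodomethane, CI
Why: Williamson O-methylation under stoichiometric control should alkylate the C7 and C6 hydroxyls, while the C5 hydroxyl, hydrogen-bonded to the C4 carbonyl, is the least acidic and least nucleophilic, which is the usual basis of partial methylation of 5-hydroxyflavones.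

Compound list
1 | comenic acid, 5-hydroxy-4-oxo-4H-pyran-2-carboxylic acid | O=C(O)c1cc(=O)c(O)co1 | starting material
2 | 6-bromo-5-hydroxy-4-oxo-4H-pyran-2-carboxylic acid | O=C(O)c1cc(=O)c(O)c(Br)o1 | intermediate
3 | methyl 6-bromo-5-methoxy-4-oxo-4H-pyran-2-carboxylate | COC(=O)c1cc(=O)c(OC)c(Br)o1 | intermediate
4 | (3-methoxyphenyl)boronic acid | COc1cccc(B(O)O)c1 | starting material
5 | methyl 5-methoxy-6-(3-methoxyphenyl)-4-oxo-4H-pyran-2-carboxylate | COC(=O)c1cc(=O)c(OC)c(-c2cccc(OC)c2)o1 | intermediate
6 | 5-methoxy-6-(3-methoxyphenyl)-4-oxo-4H-pyran-2-carboxylic acid | OC(=O)c1cc(=O)c(OC)c(-c2cccc(OC)c2)o1 | intermediate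
7 | 5-methoxy-6-(3-methoxyphenyl)-4-oxo-4H-pyran-2-carbonyl chloride | ClC(=O)c1cc(=O)c(OC)c(-c2cccc(OC)c2)o1 | intermediate
8 | chromium hexacarbonyl, Cr(CO)6 | O=C=[Cr](=C=O)(=C=O)(=C=O)(=C=O)=C=O | starting material
9 | dipotassium pentacarbonylchromate, K2Cr(CO)5 | [K+].[K+].O=C=[Cr-2](=C=O)(=C=O)(=C=O)=C=O | intermediate
10 | potassium pentacarbonyl{[5-methoxy-6-(3-methoxyphenyl)-4-oxo-4H-pyran-2-yl]oxidomethylidene}chromate | [K+].[O-]C(=[Cr](=C=O)(=C=O)(=C=O)(=C=O)=C=O)c1cc(=O)c(OC)c(-c2cccc(OC)c2)o1 | intermediate
11 | pentacarbonyl{methoxy[5-methoxy-6-(3-methoxyphenyl)-4-oxo-4H-pyran-2-yl]methylidene}chromium | COC(=[Cr](=C=O)(=C=O)(=C=O)(=C=O)=C=O)c1cc(=O)c(OC)c(-c2cccc(OC)c2)o1 | intermediate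
12 | 1,2-bis(4,4,5,5-tetramethyl-1,3,2-dioxaborolan-2-yl)ethyne | CC1(C)OB(OC1(C)C)C#CB1OC(C)(C)C(C)(C)O1 | starting material
13 | tricarbonyl(η6-arene)chromium complex of 14, Cr(CO)3 bound to ring A | COc1cccc(c1)-c1oc2c(OC)c(B3OC(C)(C)C(C)(C)O3)c(B3OC(C)(C)C(C)(C)O3)c(O)c2c(=O)c1OC.O=C=[Cr](=C=O)=C=O | intermediate
14 | 5-hydroxy-3,8-dimethoxy-2-(3-methoxyphenyl)-6,7-bis(4,4,5,5-tetramethyl-1,3,2-dioxaborolan-2-yl)chromen-4-one | COc1cccc(c1)-c1oc2c(OC)c(B3OC(C)(C)C(C)(C)O3)c(B3OC(C)(C)C(C)(C)O3)c(O)c2c(=O)c1OC | intermediate
15 | 5,6,7-trihydroxy-3,8-dimethoxy-2-(3-methoxyphenyl)chromen-4-one | COc1cccc(c1)-c1oc2c(OC)c(O)c(O)c(O)c2c(=O)c1OC | intermediate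
16 | emmaosunin, 5-hydroxy-3,6,7,8-tetramethoxy-2-(3-methoxyphenyl)chromen-4-one | COc1cccc(-c2oc3c(OC)c(OC)c(OC)c(O)c3c(=O)c2OC)c1 | target

Total step count: 8. Longest linear sequence: 8 steps (1 → 16).

Steps most likely to fail

Step 6. The alkyne or CO insertion may be diverted to cyclobutenone, furan or CO-free annulation products, the hindered alkyne may insert too slowly for the electron-poor carbene to survive, or the C–B bonds may be lost by protodeboronation. The fallback uses known chemistry, a Moore-type ring expansion of a squarate adduct; it sets out from 6 and comes back to the route at 16.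
- Protodecarboxylation of 6 (Cu2O, 1,10-phenanthroline, NMP/quinoline, 170 °C) should give 3-methoxy-2-(3-methoxyphenyl)-4H-pyran-4-one F1.
- Deprotonation next to the ring oxygen with lithium 2,2,6,6-tetramethylpiperidide (LiTMP, THF, −78 °C), the counterpart of the C2 metalation of chromones by hindered amide bases, gives [5-methoxy-6-(3-methoxyphenyl)-4-oxo-4H-pyran-2-yl]lithium F2.
- 1,2-Addition of F2 to dimethyl squarate (3,4-dimethoxycyclobut-3-ene-1,2-dione) gives racemic 4-hydroxy-2,3-dimethoxy-4-[5-methoxy-6-(3-methoxyphenyl)-4-oxo-4H-pyran-2-yl]cyclobut-2-en-1-one F3.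
- O-Methylation (MeI, Ag2O, K2CO3) gives racemic 2,3,4-trimethoxy-4-[5-methoxy-6-(3-methoxyphenyl)-4-oxo-4H-pyran-2-yl]cyclobut-2-en-1-one F4.
- Heating F4 in toluene at 110 °C should open the cyclobutenone by 4π ring opening with the methoxyl turning outward, close the dienylketene by 6π electrocyclization onto the pyranone CH and tautomerize to 16 directly. The carbinol carbon becomes C8 with its methoxyl, the two enol ether carbons become C7 and C6, and the ketene carbon becomes C5 with the free hydroxyl.

Step 5. Electron transfer from K2Cr(CO)5 to the acid chloride or the pyranone may compete with acylation, the acylate may be O-acylated by a second molecule of 7, or Me3OBF4 may alkylate the pyranone carbonyl. The fallback replaces chromate acylation by the Fischer organolithium route; it sets out from 6 and comes back at 11. The pyranone F1 and its lithio derivative F2 are made as in the fallback for step 6. F2 is added to Cr(CO)6 (THF, −78 → 0 °C) to give lithium pentacarbonyl{[5-methoxy-6-(3-methoxyphenyl)-4-oxo-4H-pyran-2-yl]oxidomethylidene}chromate F5, which is methylated with Me3OBF4 in CH2Cl2 to 11.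

Step 8. Methylation may run on to the chelated C5 hydroxyl or stop before the hindered C6 hydroxyl, and the electron-rich triol may be oxidized by air under base. The fallback separates the two tasks; it sets out from 15 and comes back at 16. Exhaustive methylation (excess MeI, K2CO3, DMF, 60 °C) gives 3,5,6,7,8-pentamethoxy-2-(3-methoxyphenyl)chromen-4-one F6. BCl3 (CH2Cl2, −78 → 0 °C) then removes only the C5 methyl group, whose oxygen chelates boron together with the C4 carbonyl.

Further compounds
F1 | step 6 | 3-methoxy-2-(3-methoxyphenyl)-4H-pyran-4-one | COc1cccc(c1)-c1occc(=O)c1OC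
F2 | step 6 | [5-methoxy-6-(3-methoxyphenyl)-4-oxo-4H-pyran-2-yl]lithium | [Li]c1cc(=O)c(OC)c(-c2cccc(OC)c2)o1
F3 | step 6 | racemic 4-hydroxy-2,3-dimethoxy-4-[5-methoxy-6-(3-methoxyphenyl)-4-oxo-4H-pyran-2-yl]cyclobut-2-en-1-one | COC1=C(OC)C(O)(C1=O)c1cc(=O)c(OC)c(-c2cccc(OC)c2)o1
F4 | step 6 | racemic 2,3,4-trimethoxy-4-[5-methoxy-6-(3-methoxyphenyl)-4-oxo-4H-pyran-2-yl]cyclobut-2-en-1-one | COC1=C(OC)C(OC)(C1=O)c1cc(=O)c(OC)c(-c2cccc(OC)c2)o1
F5 | step 5 | lithium pentacarbonyl{[5-methoxy-6-(3-methoxyphenyl)-4-oxo-4H-pyran-2-yl]oxidomethylidene}chromate | [Li+].[O-]C(=[Cr](=C=O)(=C=O)(=C=O)(=C=O)=C=O)c1cc(=O)c(OC)c(-c2cccc(OC)c2)o1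
F6 | step 8 | 3,5,6,7,8-pentamethoxy-2-(3-methoxyphenyl)chromen-4-one | COc1cccc(c1)-c1oc2c(OC)c(OC)c(OC)c(OC)c2c(=O)c1OC
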